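A direct plan would open the meso anhydride cis-2,3-dimethylsuccinic anhydride A1 enantioselectively with N,O-dimethylhydroxylamine to the amide acid A2, add the ring A aryl Grignard reagent, and reduce the keto acid in two stages to (2R,3R)-4-(3,5-dimethoxyphenyl)-2,3-dimethylbutanal A3.
The ring B aryllithium and acid would then close ring C by Friedel–Crafts attack of ring A on the C7' cation (C2–C7' bond) to the 4-deoxy cyclolignan A4, and a directed metalation, borylation and oxidation would add the C4 hydroxyl last.
Weakest steps of that plan: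
- The desymmetrising aminolysis of A1: an untested pairing of catalyst and nucleophile on which the absolute configuration of every stereocentre would rest.
- The ketone-to-methylene and acid-to-aldehyde adjustments: two redox operations that build nothing and carry an enolisable α-stereocentre past acid and hydride.
- The late hydroxylation of A4: excess butyllithium on the finished skeleton would have to choose C4–H over the positions ortho to the ring B phenoxide and over the doubly benzylic C7'–H, whose removal would epimerise C7'.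

**Retrosynthetic overview**
Ring C is cut across two bonds at once, C7'–C8' and C7–C8: a photoenolisation/Diels–Alder reaction joins a ring A 2-methylbenzaldehyde (formyl carbon = C7', ortho-methyl = C7) with tiglic aldehyde, used as a cis-2-butene equivalent.
The E geometry of tiglic aldehyde writes the cis C8/C8' dimethyl pair in one suprafacial event; its formyl group is then excised by rhodium with retention.
The C7' hydroxyl left by the photoenol is the leaving group for the last C–C bond (C7'–C1'): guaiacol adds anti to both methyl groups, which gives the 7',8'-trans relation.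
Ring order: ring A is bought with all three oxygens in place, ring C is closed by [4+2], ring B is attached last.
The design has no meso desymmetrisation, no enolisable carbonyl next to a stereocentre that is kept, no late hydroxylation, and one protecting group.

Key step: step 3

Remark: whichever enantiomer of the ligand delivers the (2S,3R) configuration of the Diels–Alder adduct would be used; the C1 configuration of the adduct and of the tetralol is drawn for the endo mode and has no bearing on the target, because C7' is ionised in step 5.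

Step 1
Reactants: 1 2,6-dimethoxy-4-methylphenol
Product: 2 2-(benzyloxy)-1,3-dimethoxy-5-methylbenzene
Conditions: BnBr (1.2 equiv), K2CO3 (2 equiv), DMF, 60 °C
Reagents that add atoms: benzyl bromide, BrCc1ccccc1
Why: Williamson ether synthesis on the phenoxide; the benzyl ether masks the C4 oxygen through the electrophilic, photochemical and acidic steps and is the only protecting group of the route.

Step 2
Reactants: 2 2-(benzyloxy)-1,3-dimethoxy-5-methylbenzene
Product: 4 3-(benzyloxy)-2,4-dimethoxy-6-methylbenzaldehyde, via aryl iminium salt 3 (not isolated)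
Conditions: POCl3 (1.5 equiv), DMF, 0 → 70 °C; then H2O, rt
Reagents that add atoms: N,N-dimethylformamide, CN(C)C=O; water, O
Why: Vilsmeier–Haack formylation; the two free ring positions are equivalent and each is ortho to one methoxy group, para to the other and ortho to the methyl group, so a single aldehyde should form with the formyl group (future C7') next to the methyl group (future C7).

Step 3
Reactants: 4 3-(benzyloxy)-2,4-dimethoxy-6-methylbenzaldehyde; 5 (E)-2-methylbut-2-enal (tiglic aldehyde)
Product: 7 (1R,2S,3R)-7-(benzyloxy)-1-hydroxy-6,8-dimethoxy-2,3-dimethyl-1,2,3,4-tetrahydronaphthalene-2-carbaldehyde, via photoenol 6 (not isolated)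
Conditions: Ti(Oi-Pr)4 (1.2 equiv), TADDOL [trans-2,2-dimethyl-α,α,α',α'-tetraphenyl-1,3-dioxolane-4,5-dimethanol] (1.3 equiv, the enantiomer that gives the (2S,3R) adduct), 5 (3 equiv), toluene, degassed, 365 nm LED, 0 °C; aq potassium sodium tartrate
Reagents that add atoms: none
Why: Proposed new method: 365 nm light excites 4, and the triplet aldehyde moves a hydrogen from its ortho-methyl group to its own carbonyl oxygen to give photoenol 6, a hydroxy-o-quinodimethane that should be held as a dienolate on the chiral titanium TADDOLate together with the formyl group of 5 and add to the C=C bond of 5 in a suprafacial [4+2] cycloaddition. The closest known reaction type is the Ti(Oi-Pr)4/TADDOL-mediated enantioselective photoenolisation/Diels–Alder reaction of electron-rich 2-methylbenzaldehydes with enones, α-substituted ones included; an acyclic α-methyl enal as the dienophile is the step beyond it. Ring C closes in an intermolecular Diels–Alder mode through the two bonds C7'–C8' and C7–C8, and ring A regains its aromaticity. C8' and C8 are set as a pair: their cis-dimethyl relation follows from the E geometry of 5 and the concerted addition, their absolute configuration from the face of 5 that the TADDOLate leaves open, and the C7' carbinol from the endo (chelate) alignment of the formyl group, which is not needed later. The step needs regiocontrol, which the polarisation of the 1-hydroxy diene should secure (its CH2 terminus C7 bonds to the β-carbon of the enal), and it needs 5 to keep its geometry, which should hold because the intramolecular hydrogen transfer in triplet 4 outruns energy transfer to 5 and 5 hardly absorbs at 365 nm.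

Step 4
Reactants: 7 (1R,2S,3R)-7-(benzyloxy)-1-hydroxy-6,8-dimethoxy-2,3-dimethyl-1,2,3,4-tetrahydronaphthalene-2-carbaldehyde
Product: 8 (1S,2R,3R)-7-(benzyloxy)-6,8-dimethoxy-2,3-dimethyl-1,2,3,4-tetrahydronaphthalen-1-ol
Conditions: RhCl(PPh3)3 (1.1 equiv), toluene, 110 °C
Reagents that add atoms: none
Why: Tsuji–Wilkinson decarbonylation: oxidative addition of the formyl C–H bond to monovalent rhodium, extrusion of CO and C–H reductive elimination proceed with retention at the migrating carbon, so hydrogen should take the place of the formyl group at C8' and the two methyl groups stay cis (the descriptor at C2 changes only by priority); the aldehyde has no α-hydrogen and cannot epimerise before it is removed.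

Step 5
Reactants: 8 (1S,2R,3R)-7-(benzyloxy)-6,8-dimethoxy-2,3-dimethyl-1,2,3,4-tetrahydronaphthalen-1-ol; 9 2-methoxyphenol (guaiacol)
Product: 10 4-[(1R,2R,3R)-7-(benzyloxy)-6,8-dimethoxy-2,3-dimethyl-1,2,3,4-tetrahydronaphthalen-1-yl]-2-methoxyphenol
Conditions: 9 (5 equiv), CF3CO2H (2 equiv), CH2Cl2, −40 → 0 °C; aq NaHCO3
Reagents that add atoms: none
Why: Intermolecular Friedel–Crafts alkylation: the acid ionises the C7' hydroxyl to a cation stabilised by the ortho and para methoxy groups of ring A, guaiacol should attack through its carbon para to the hydroxyl (its stronger donor) and on the face opposite to the cis methyl groups at C8' and C8, which both half-chair conformers of the cation leave open, so that C7' is set as R with the 7',8'-trans relation under substrate control.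

Step 6
Reactants: 10 4-[(1R,2R,3R)-7-(benzyloxy)-6,8-dimethoxy-2,3-dimethyl-1,2,3,4-tetrahydronaphthalen-1-yl]-2-methoxyphenol
Product: 11 (−)-(7'R,8R,8'R)-4,4'-dihydroxy-3,3',5-trimethoxy-2,7'-cyclolignan [(6R,7R,8R)-8-(4-hydroxy-3-methoxyphenyl)-1,3-dimethoxy-6,7-dimethyl-5,6,7,8-tetrahydronaphthalen-2-ol]
Conditions: H2 (1 atm), 10% Pd/C, EtOAc–EtOH, rt
Reagents that add atoms: none
Why: Hydrogenolysis of the aryl benzyl ether should free the C4 phenol; the diaryl methine C7' carries no heteroatom and is not cleaved, and no stereocentre is touched.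

## Compound list
1 | 2,6-dimethoxy-4-methylphenol | COc1cc(C)cc(OC)c1O | starting material
2 | 2-(benzyloxy)-1,3-dimethoxy-5-methylbenzene | COc1cc(C)cc(OC)c1OCc1ccccc1 | intermediate
3 | N-{[3-(benzyloxy)-2,4-dimethoxy-6-methylphenyl]methylidene}-N-methylmethanaminium dichlorophosphate | C[N+](C)=Cc1c(C)cc(OC)c(OCc2ccccc2)c1OC.[O-]P(=O)(Cl)Cl | intermediate
4 | 3-(benzyloxy)-2,4-dimethoxy-6-methylbenzaldehyde | Cc1cc(OC)c(OCc2ccccc2)c(OC)c1C=O | intermediate
5 | (E)-2-methylbut-2-enal (tiglic aldehyde) | C/C=C(\C)C=O | starting material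
6 | [3-(benzyloxy)-2,4-dimethoxy-6-methylidenecyclohexa-2,4-dien-1-ylidene]methanol, photoenol with the hydroxyl pointing away from the methylidene group (CIP descriptor Z) | O/C=C1/C(=C)C=C(OC)C(OCc2ccccc2)=C1OC | intermediate
7 | (1R,2S,3R)-7-(benzyloxy)-1-hydroxy-6,8-dimethoxy-2,3-dimethyl-1,2,3,4-tetrahydronaphthalene-2-carbaldehyde | O[C@@H]1c2c(cc(OC)c(OCc3ccccc3)c2OC)C[C@@H](C)[C@]1(C)C=O | intermediate
8 | (1S,2R,3R)-7-(benzyloxy)-6,8-dimethoxy-2,3-dimethyl-1,2,3,4-tetrahydronaphthalen-1-ol | O[C@@H]1c2c(cc(OC)c(OCc3ccccc3)c2OC)C[C@@H](C)[C@H]1C | intermediate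
9 | 2-methoxyphenol (guaiacol) | COc1ccccc1O | starting material
10 | 4-[(1R,2R,3R)-7-(benzyloxy)-6,8-dimethoxy-2,3-dimethyl-1,2,3,4-tetrahydronaphthalen-1-yl]-2-methoxyphenol | COc1cc([C@@H]2c3c(cc(OC)c(OCc4ccccc4)c3OC)C[C@@H](C)[C@H]2C)ccc1O | intermediate
11 | (−)-(7'R,8R,8'R)-4,4'-dihydroxy-3,3',5-trimethoxy-2,7'-cyclolignan = (6R,7R,8R)-8-(4-hydroxy-3-methoxyphenyl)-1,3-dimethoxy-6,7-dimethyl-5,6,7,8-tetrahydronaphthalen-2-ol | COc1cc([C@@H]2c3c(cc(OC)c(O)c3OC)C[C@@H](C)[C@H]2C)ccc1O | target

Total step count: 6. Longest linear sequence: 6 steps (1 → 11).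

**Steps most likely to fail**

Step 3 (proposed new method).
- What may go wrong: triplet energy transfer from excited 4 may isomerise 5 and erode the cis-dimethyl relation; the titanium complex may give poor facial control with an aldehyde dienophile; the dienolate may add to the formyl group of 5 instead of to its C=C bond.
- Fallback, in known chemistry, from 5 to 10: the tiglyl unit would be delivered as a nucleophile instead of as a dienophile.
- 5 would be reduced (NaBH4, CeCl3·7H2O, MeOH) to (E)-2-methylbut-2-en-1-ol F1 and borylated (B2pin2, Pd(MeCN)4(BF4)2 cat., DMSO–MeOH) to 4,4,5,5-tetramethyl-2-[(E)-2-methylbut-2-enyl]-1,3,2-dioxaborolane F2.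
- Commercial 4-bromo-2,6-dimethoxyphenol would be benzylated to 2-(benzyloxy)-5-bromo-1,3-dimethoxybenzene F3, lithiated between bromine and methoxy (LDA, THF, −78 °C) and formylated with DMF to 3-(benzyloxy)-6-bromo-2,4-dimethoxybenzaldehyde F4.
- Chiral phosphoric acid-catalysed allylboration of F4 with F2 ((R)-TRIP or its enantiomer, toluene, −30 °C) should give the anti alcohol (1R,2R)-1-[3-(benzyloxy)-6-bromo-2,4-dimethoxyphenyl]-2,3-dimethylbut-3-en-1-ol F5, which sets C8'.
- Hydroboration with 9-BBN-H (2.5 equiv) should set C8 by 1,2-induction from C8' and give (1R,2R,3R)-1-[3-(benzyloxy)-6-bromo-2,4-dimethoxyphenyl]-4-(9-borabicyclo[3.3.1]nonan-9-yl)-2,3-dimethylbutan-1-ol F6 (held as its O-borinate in the flask).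
- Intramolecular B-alkyl Suzuki coupling (PdCl2(dppf), K3PO4, DMF–H2O, 60 °C) would close ring C at the C1–C7 bond to (1R,2R,3R)-7-(benzyloxy)-6,8-dimethoxy-2,3-dimethyl-1,2,3,4-tetrahydronaphthalen-1-ol F7, the C1 epimer of 8.
- F7 gives the same cation under the conditions of step 5 and so returns to the route at 10.

Step 5.
- What may go wrong: attack of the cation on the guaiacol carbon para to the methoxy group instead of para to the hydroxyl; loss of the C8' proton from the cation and re-protonation, which would scramble C8'.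
- Fallback, from 8 to 11: commercial 2-bromo-6-methoxyphenol would replace 9. Its bromine sits next to the competing carbon and should leave only the position para to the hydroxyl open.
- The arylation would give 4-[(1R,2R,3R)-7-(benzyloxy)-6,8-dimethoxy-2,3-dimethyl-1,2,3,4-tetrahydronaphthalen-1-yl]-2-bromo-6-methoxyphenol F10.
- Hydrogenolysis as in step 6 with added NaOAc would remove bromine and benzyl together and rejoin the route at 11.

Step 4.
- What may go wrong: retro-aldol opening of the β-hydroxy aldehyde or loss of the β-hydroxyl from the alkyl rhodium intermediate at 110 °C; slow CO extrusion at the quaternary carbon.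
- Fallback, from 7 to 10: the carbinol would be masked first, so that both pathways are closed by structure.
- 7 would be silylated (TBSOTf, 2,6-lutidine, CH2Cl2, −78 °C) to (1R,2S,3R)-7-(benzyloxy)-1-[(tert-butyldimethylsilyl)oxy]-6,8-dimethoxy-2,3-dimethyl-1,2,3,4-tetrahydronaphthalene-2-carbaldehyde F8.
- F8 would be decarbonylated with RhCl(PPh3)3 to tert-butyl{[(1S,2R,3R)-7-(benzyloxy)-6,8-dimethoxy-2,3-dimethyl-1,2,3,4-tetrahydronaphthalen-1-yl]oxy}dimethylsilane F9.
- F9 would go directly into step 5, where the acid ionises the benzylic silyl ether to the same cation, and the route is rejoined at 10.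

## Further compounds
F1 | step 3 | (E)-2-methylbut-2-en-1-ol | C/C=C(\C)CO
F2 | step 3 | 4,4,5,5-tetramethyl-2-[(E)-2-methylbut-2-enyl]-1,3,2-dioxaborolane | C/C=C(\C)CB1OC(C)(C)C(C)(C)O1
F3 | step 3 | 2-(benzyloxy)-5-bromo-1,3-dimethoxybenzene | COc1cc(Br)cc(OC)c1OCc1ccccc1
F4 | step 3 | 3-(benzyloxy)-6-bromo-2,4-dimethoxybenzaldehyde | COc1cc(Br)c(C=O)c(OC)c1OCc1ccccc1
F5 | step 3 | (1R,2R)-1-[3-(benzyloxy)-6-bromo-2,4-dimethoxyphenyl]-2,3-dimethylbut-3-en-1-ol | O[C@@H](c1c(Br)cc(OC)c(OCc2ccccc2)c1OC)[C@H](C)C(C)=C
F6 | step 3 | (1R,2R,3R)-1-[3-(benzyloxy)-6-bromo-2,4-dimethoxyphenyl]-4-(9-borabicyclo[3.3.1]nonan-9-yl)-2,3-dimethylbutan-1-ol | O[C@@H](c1c(Br)cc(OC)c(OCc2ccccc2)c1OC)[C@H](C)[C@H](C)CB1C2CCCC1CCC2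
F7 | step 3 | (1R,2R,3R)-7-(benzyloxy)-6,8-dimethoxy-2,3-dimethyl-1,2,3,4-tetrahydronaphthalen-1-ol | O[C@H]1c2c(cc(OC)c(OCc3ccccc3)c2OC)C[C@@H](C)[C@H]1C
F8 | step 4 | (1R,2S,3R)-7-(benzyloxy)-1-[(tert-butyldimethylsilyl)oxy]-6,8-dimethoxy-2,3-dimethyl-1,2,3,4-tetrahydronaphthalene-2-carbaldehyde | CC(C)(C)[Si](C)(C)O[C@@H]1c2c(cc(OC)c(OCc3ccccc3)c2OC)C[C@@H](C)[C@]1(C)C=O
F9 | step 4 | tert-butyl{[(1S,2R,3R)-7-(benzyloxy)-6,8-dimethoxy-2,3-dimethyl-1,2,3,4-tetrahydronaphthalen-1-yl]oxy}dimethylsilane | CC(C)(C)[Si](C)(C)O[C@@H]1c2c(cc(OC)c(OCc3ccccc3)c2OC)C[C@@H](C)[C@H]1C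
F10 | step 5 | 4-[(1R,2R,3R)-7-(benzyloxy)-6,8-dimethoxy-2,3-dimethyl-1,2,3,4-tetrahydronaphthalen-1-yl]-2-bromo-6-methoxyphenol | COc1cc([C@@H]2c3c(cc(OC)c(OCc4ccccc4)c3OC)C[C@@H](C)[C@H]2C)cc(Br)c1O
A1 | direct plan | cis-2,3-dimethylsuccinic anhydride, (3R,4S)-3,4-dimethyloxolane-2,5-dione (meso) | O=C1[C@@H](C)[C@H](C(=O)O1)C
A2 | direct plan | (2R,3S)-4-[methoxy(methyl)amino]-2,3-dimethyl-4-oxobutanoic acid | CON(C)C(=O)[C@@H](C)[C@H](C(=O)O)C
A3 | direct plan | (2R,3R)-4-(3,5-dimethoxyphenyl)-2,3-dimethylbutanal | COc1cc(cc(OC)c1)C[C@@H](C)[C@H](C=O)C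
A4 | direct plan | 4-[(1R,2R,3R)-6,8-dimethoxy-2,3-dimethyl-1,2,3,4-tetrahydronaphthalen-1-yl]-2-methoxyphenol | COc1cc([C@@H]2c3c(cc(OC)cc3OC)C[C@@H](C)[C@H]2C)ccc1O
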